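## Analysis of the target

The target (11) is a flavone, with ring A the benzo ring C4a–C5–C6–C7–C8–C8a, ring C the 4-pyranone O1–C2–C3–C4–C4a–C8a, and ring B the para-disubstituted phenyl on C2. Ring A carries oxygen on C5, C7 and C8a and the acyl carbon C4 on C4a, so it is an acylphloroglucinol. Continuing through C4 and C2, every second carbon of the nine-carbon run from C2 through C3, C4, C4a and around ring A is oxygenated, which is the imprint of a folded poly-β-carbonyl chain. The methoxy group on C3 is the one oxygen that lies outside this alternating pattern. There are no stereocenters, and the prenyl double bond has no geometry because it ends in two identical methyl groups. The aryl prenyl ether is the sensitive group: it does not tolerate strong Brønsted or Lewis acids, hydrogenation, electrophilic halogen, or heating towards 180 °C. The real difficulty is the differentiation of four oxygen substituents in three states (free 5-OH and 7-OH, 3-OMe, 4'-O-prenyl). The 7-OH is the most acidic phenol, so neither O-3 nor O-4' can be alkylated selectively late. The methyl and prenyl groups must therefore arrive with the building blocks, and the ring A hydroxyls must appear free, without a deprotection the prenyl ether would not survive.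

## Retrosynthetic reasoning

Chain numbering used below: chain C9 = flavone C2, chain C8 = C3, chain C7 = C4, chain C6 = C4a, chain C1 to C5 = the other five carbons of ring A.

**11 to 10, cut O1–C2.** Ring C is opened to the 2,4,6-trihydroxyphenyl ketone 10, in which C2 is the β-carbon of a β-methoxy enone. The forward reaction is an intramolecular addition–elimination by an ortho phenoxide. Ring A of 10 is symmetric, so either ortho hydroxyl gives the same flavone and no regiochemistry has to be controlled.

**10 to 9, cut C4a–C5.** This is the bond between the acylated ring carbon and an oxygen-bearing ring carbon. Cutting it unfolds the whole of ring A into the linear 3,5,7-triketo ester 9. The forward reaction is a Claisen condensation of chain C6 onto the ester carbon C1, followed by aromatisation. The cut is made here because all six ring A carbons then come from one chain, and the three ring oxygens are simply the chain carbonyl oxygens, set free without any protecting group. The aldol-type cut (C2 to C7) would leave a carboxyl group on the ring, and the usual cut through ring C alone would leave ring A to be bought.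

**9 to 8, mask the 3,5-dioxo ester terminus.** Chain C1 to C5 is stored as the 4-hydroxy-2-pyranone ring of 8, a stable, handleable form of the triketo ester. The forward reaction is base-induced alcoholysis of the lactone. The three disconnections so far are one forward operation, step 5.

**8 to 6 + 7, cut C4–C4a (chain C6–C7).** The methyl carbon of pyranone 7, as its dianion, is acylated by ester 6. Compound 7 supplies all six carbons of ring A in one commercial piece. In 6 the future C2 is a methyl enol ether, which does three jobs: it removes the acidic hydrogen at the future C3, which would otherwise quench the dianion; it turns the future C4 carbonyl into a vinylogous ester that resists aldol attack; and it provides the leaving group for ring C closure.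

**6 to 5, cut the enol O–CH3 bond.** The forward reaction is O-methylation of the enolate of β-keto ester 5.

**5 to 3 + 4, cut C2–C3.** A crossed Claisen condensation joins the enolate of 4 to the non-enolisable aryl ester 3. The 3-methoxy group of the target comes in with 4 and is never a free hydroxyl.

**3 to 1 + 2, cut the O–prenyl bond.** A Williamson ether synthesis places the prenyl group on the only phenol present at that stage.

## Alternatives that were turned down

**Alternative 1:** the textbook disconnection, O1–C2 and C2–C3 (Allan–Robinson or Baker–Venkataraman). The forward key step heats 2-methoxy-1-(2,4,6-trihydroxyphenyl)ethan-1-one A1 with 4-[(3-methylbut-2-en-1-yl)oxy]benzoic anhydride A2 and the salt of the corresponding acid, then hydrolyses the phenol esters. It was turned down for three reasons. Ring A and its three oxygens are bought, so the key step builds only ring C. The melt temperature lies in the range where an aryl prenyl ether rearranges or cleaves, so the sensitive group is at risk in the key step itself. O-acylation of the free phenols runs ahead of C-acylation, so several equivalents of the prenylated acyl unit are consumed and a separate hydrolysis is needed.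

**Alternative 2:** an aryne annulation that forms O1–C8a and C4–C4a in one operation. The aryne is released by fluoride from 3,5-bis(methoxymethoxy)-2-(trimethylsilyl)phenyl trifluoromethanesulfonate A3. The enolate oxygen of 5 would add to it, and the aryl anion would then attack the ester of 5 to give 3-methoxy-5,7-bis(methoxymethoxy)-2-{4-[(3-methylbut-2-en-1-yl)oxy]phenyl}-4H-chromen-4-one A4, which would be deprotected. The regiochemistry is sound: the nucleophile adds to the aryne carbon remote from the flanking alkoxy group, and the carbanion forms next to that group, at the future C4a. It was turned down because the enolate of 5 is ambident. Carbon arylation followed by attack on the ketone and fragmentation (acyl-alkylation) gives the wrong connectivity, and nothing in 5 favours oxygen attack. In addition, A3 costs four or five steps with protecting groups, and the final acetal cleavage needs acid that threatens the prenyl ether.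

**Alternative 3:** oxidative cyclisation of a chalcone (Algar–Flynn–Oyamada), which forms O1–C2 and the C3–O bond. (E)-1-[2-Hydroxy-4,6-bis(methoxymethoxy)phenyl]-3-{4-[(3-methylbut-2-en-1-yl)oxy]phenyl}prop-2-en-1-one A5 would be treated with alkaline peroxide to give 3-hydroxy-5,7-bis(methoxymethoxy)-2-{4-[(3-methylbut-2-en-1-yl)oxy]phenyl}-4H-chromen-4-one A6, followed by methylation at O-3 and acetal cleavage. It was turned down because the 6'-oxygen substituent twists the carbonyl out of the ring plane, which steers the phenoxide to the α-carbon (5-exo) and so towards an aurone. The C3 oxygen is also introduced and then methylated in two steps, where 4 delivers it ready-made, and the protection and acidic deprotection of ring A lengthen the route to six or seven steps.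

Key step: step 5

Remark: compounds 6, 8, 9 and 10 are carried as E/Z mixtures at the enol ether double bond and their SMILES carry no geometry, because this carbon becomes the aromatic C2 of ring C. Compound 5 is racemic and its stereocenter is erased in step 3.

## Route

Step 1
Reactants: 1 methyl 4-hydroxybenzoate; 2 1-bromo-3-methylbut-2-ene (prenyl bromide)
Product: 3 methyl 4-[(3-methylbut-2-en-1-yl)oxy]benzoate
Conditions: K2CO3, DMF, 25 °C
Reagents that add atoms: none
Why: Williamson ether synthesis; the phenoxide, acidified by the para ester, should displace the primary allylic bromide by SN2 at oxygen, and at room temperature in a dipolar aprotic solvent carbon alkylation and SN2' attack should not compete.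

Step 2
Reactants: 3 methyl 4-[(3-methylbut-2-en-1-yl)oxy]benzoate; 4 methyl 2-methoxyacetate
Product: 5 methyl 2-methoxy-3-{4-[(3-methylbut-2-en-1-yl)oxy]phenyl}-3-oxopropanoate (racemic)
Conditions: 4 (1.3 equiv), LiN(SiMe3)2 (2.3 equiv), THF, −78 °C; then 3, −78 to 0 °C; AcOH quench
Reagents that add atoms: none
Why: Crossed Claisen condensation of the lithium enolate of 4 with the non-enolisable aryl ester 3; the second equivalent of base converts 5 into its enolate, which drives the reaction and shields the new ketone.

Step 3
Reactants: 5 methyl 2-methoxy-3-{4-[(3-methylbut-2-en-1-yl)oxy]phenyl}-3-oxopropanoate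
Product: 6 methyl 2,3-dimethoxy-3-{4-[(3-methylbut-2-en-1-yl)oxy]phenyl}prop-2-enoate (E/Z mixture)
Conditions: KOtBu (1.05 equiv), THF–DMPU, 0 °C; then Me2SO4, 0 to 25 °C
Reagents that add atoms: dimethyl sulfate, COS(=O)(=O)OC
Why: O-alkylation of a β-keto ester enolate; a hard methylating agent, a potassium counter-ion in a dipolar aprotic medium and a fully substituted, oxygen-bearing α-carbon should all direct methylation to the ketone oxygen.

Step 4
Reactants: 7 4-hydroxy-6-methyl-2H-pyran-2-one (as its dilithium dianion); 6 methyl 2,3-dimethoxy-3-{4-[(3-methylbut-2-en-1-yl)oxy]phenyl}prop-2-enoate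
Product: 8 6-(3,4-dimethoxy-4-{4-[(3-methylbut-2-en-1-yl)oxy]phenyl}-2-oxobut-3-en-1-yl)-4-hydroxy-2H-pyran-2-one
Conditions: 7 (2.2 equiv), LiN(iPr)2 (4.5 equiv), THF–DMPU, −78 to −20 °C; then 6 (1 equiv), −78 to 0 °C; AcOH quench
Reagents that add atoms: none
Why: Acylation of the dianion of 7 at its methyl carbon, the last-formed and most nucleophilic site, by the ester of 6, which has no acidic hydrogen; attack at the ester carbonyl is expected over conjugate attack because the β-carbon is tetrasubstituted and carries two donors, and the excess dianion absorbs the acidic methylene of 8.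

Step 5
Reactants: 8 6-(3,4-dimethoxy-4-{4-[(3-methylbut-2-en-1-yl)oxy]phenyl}-2-oxobut-3-en-1-yl)-4-hydroxy-2H-pyran-2-one
Product: 11 5,7-dihydroxy-3-methoxy-2-{4-[(3-methylbut-2-en-1-yl)oxy]phenyl}-4H-chromen-4-one, via triketo ester 9 (not isolated), via trihydroxyphenyl ketone 10 (not isolated)
Conditions: Mg(OMe)2 (8 equiv), MeOH, reflux; then AcOH, 50 °C
Reagents that add atoms: none
Why: Methoxide from Mg(OMe)2 should open the lactone of 8 at its carbonyl carbon to the magnesium chelate of the 3,5,7-triketo methyl ester 9, the known behaviour of 4-hydroxy-6-alkyl-2-pyranones in this medium; the methoxy group taken up here is released again in the next event. The carbanion at chain C6, flanked by the C5 and C7 carbonyls, then attacks the ester carbon C1 (Claisen condensation, 6-exo-trig closure of ring A), methoxide leaves and the cyclohexanetrione tautomerises irreversibly to 10; the closest known reaction type is the magnesium methoxide-mediated conversion of 6-(2-oxoalkyl)-4-hydroxy-2-pyranones and 3,5,7-triketo esters into acylphloroglucinols. An ortho phenoxide of 10 then adds to the enol ether carbon (6-endo-trig oxa-Michael addition) and methoxide is expelled, which closes ring C as the aromatic 4-pyranone, the known closure of 2-hydroxyaryl β-alkoxyvinyl ketones to chromones; the acetic acid treatment completes it through the protonated enone. If the C5 enolate oxygen displaces the enol ether methoxy group before the Claisen step, the resulting 4-pyranone has only the Claisen closure left open and ends at the same product, so both orders converge on 11. No stereocenter is formed and the enol ether geometry is irrelevant. The selectivity needed is Claisen closure (C6 to C1) over aldol closure (C2 to C7) and over carbon attack of C4 on C9: the C7 carbonyl is a vinylogous ester next to a fully substituted carbon, C9 is tetrasubstituted and carries two donors, C8 has no hydrogen and cannot act as a nucleophile, and the methoxide medium keeps C1 an ester and not an unreactive carboxylate, while divalent magnesium holds the dicarbonyl units in the chelated fold. Ring A of 10 is symmetric, so either ortho hydroxyl gives the same flavone, and methoxide exchange at the enol ether is degenerate. The prenyl ether meets only methoxide in methanol and dilute acetic acid, both of which it should tolerate.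

## Compound list

1 | methyl 4-hydroxybenzoate | COC(=O)c1ccc(O)cc1 | starting material
2 | 1-bromo-3-methylbut-2-ene | CC(C)=CCBr | starting material
3 | methyl 4-[(3-methylbut-2-en-1-yl)oxy]benzoate | COC(=O)c1ccc(OCC=C(C)C)cc1 | intermediate
4 | methyl 2-methoxyacetate | COCC(=O)OC | starting material
5 | methyl 2-methoxy-3-{4-[(3-methylbut-2-en-1-yl)oxy]phenyl}-3-oxopropanoate (racemic) | COC(=O)C(OC)C(=O)c1ccc(OCC=C(C)C)cc1 | intermediate
6 | methyl 2,3-dimethoxy-3-{4-[(3-methylbut-2-en-1-yl)oxy]phenyl}prop-2-enoate (E/Z mixture) | COC(=O)C(OC)=C(OC)c1ccc(OCC=C(C)C)cc1 | intermediate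
7 | 4-hydroxy-6-methyl-2H-pyran-2-one | CC1=CC(O)=CC(=O)O1 | starting material
8 | 6-(3,4-dimethoxy-4-{4-[(3-methylbut-2-en-1-yl)oxy]phenyl}-2-oxobut-3-en-1-yl)-4-hydroxy-2H-pyran-2-one (E/Z mixture) | COC(C(=O)CC1=CC(O)=CC(=O)O1)=C(OC)c1ccc(OCC=C(C)C)cc1 | intermediate
9 | methyl 8,9-dimethoxy-9-{4-[(3-methylbut-2-en-1-yl)oxy]phenyl}-3,5,7-trioxonon-8-enoate (E/Z mixture, magnesium chelate in the flask) | COC(=O)CC(=O)CC(=O)CC(=O)C(OC)=C(OC)c1ccc(OCC=C(C)C)cc1 | intermediate (not isolated)
10 | 2,3-dimethoxy-3-{4-[(3-methylbut-2-en-1-yl)oxy]phenyl}-1-(2,4,6-trihydroxyphenyl)prop-2-en-1-one (E/Z mixture) | COC(C(=O)c1c(O)cc(O)cc1O)=C(OC)c1ccc(OCC=C(C)C)cc1 | intermediate (not isolated)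
11 | 5,7-dihydroxy-3-methoxy-2-{4-[(3-methylbut-2-en-1-yl)oxy]phenyl}-4H-chromen-4-one | COc1c(-c2ccc(OCC=C(C)C)cc2)oc2cc(O)cc(O)c2c1=O | target

## Step count and risk

Total step count: 5. Longest linear sequence: 5 steps (1 to 3 to 5 to 6 to 8 to 11); 2, 4 and 7 enter as commercial materials.

**Step 5 (key step).** The chain may fold in the wrong mode: aldol closure from chain C2 onto the C7 carbonyl, carbon attack of C4 on the enol ether carbon, or retro-Claisen cleavage of the C6–C7 bond by methoxide. The pyranone anion may also open too slowly, because it is electron-rich. The fallback buys ring A instead of folding it; it sets out from 3 and comes back at 11. Ester 3 is saponified (LiOH, THF–water) to 4-[(3-methylbut-2-en-1-yl)oxy]benzoic acid F1. This is converted under neutral conditions with 1-chloro-N,N,2-trimethylprop-1-en-1-amine into 4-[(3-methylbut-2-en-1-yl)oxy]benzoyl chloride F2. 2-Methoxy-1-(2,4,6-trihydroxyphenyl)ethan-1-one F3 (the same compound as A1, commercial or made by acylation of the parent triphenol) is converted with LiN(SiMe3)2 (about 4.5 equiv, THF, −78 °C) into its tetraanion. This is acylated at carbon by F2 to give 2-methoxy-1-{4-[(3-methylbut-2-en-1-yl)oxy]phenyl}-3-(2,4,6-trihydroxyphenyl)propane-1,3-dione F4. Warming F4 in AcOH with NaOAc should close ring C by cyclodehydration to 11.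

**Step 4.** The carbanion may add to the β-carbon of the push–pull acrylate and displace its methoxy group instead of attacking the ester carbonyl. The ester, deactivated as a vinylogous carbonate, may also react too slowly, so that the dianion decays. The fallback replaces ester acylation by addition to an aldehyde and re-oxidation; it sets out from 6 and comes back at 8. Ester 6 is reduced with iBu2AlH (CH2Cl2, −78 °C) to 2,3-dimethoxy-3-{4-[(3-methylbut-2-en-1-yl)oxy]phenyl}prop-2-en-1-ol F5. This is oxidised with MnO2 to 2,3-dimethoxy-3-{4-[(3-methylbut-2-en-1-yl)oxy]phenyl}prop-2-enal F6. The dianion of 7 adds to the aldehyde carbonyl to give 4-hydroxy-6-(2-hydroxy-3,4-dimethoxy-4-{4-[(3-methylbut-2-en-1-yl)oxy]phenyl}but-3-en-1-yl)-2H-pyran-2-one F7. MnO2 oxidation of this allylic alcohol returns to 8.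

**Step 3.** Methylation may occur at carbon and not at oxygen of the ambident enolate, giving a quaternary α-methyl compound that cannot be carried on. The fallback avoids enolate alkylation altogether; it sets out from 5 and comes back at 6. Ketone 5 is ketalised with trimethyl orthoformate and a catalytic amount of camphorsulfonic acid in MeOH to methyl 2,3,3-trimethoxy-3-{4-[(3-methylbut-2-en-1-yl)oxy]phenyl}propanoate F8. One methoxy group is then eliminated with Me3SiOTf and iPr2NEt (CH2Cl2, −20 °C) to give 6.

**Step 2.** The enolate of 4 may condense with itself faster than it attacks the electron-rich and therefore sluggish aryl ester 3, leading to low conversion. The fallback uses an aldehyde electrophile and a later oxidation; it sets out from 2 and comes back at 5. Bromide 2 alkylates 4-hydroxybenzaldehyde F9 (commercial; K2CO3, DMF) to give 4-[(3-methylbut-2-en-1-yl)oxy]benzaldehyde F10. Aldol addition of the lithium enolate of 4 (LiN(iPr)2, THF, −78 °C) gives methyl 3-hydroxy-2-methoxy-3-{4-[(3-methylbut-2-en-1-yl)oxy]phenyl}propanoate F11 as a mixture of diastereomers. Oxidation with Dess–Martin periodinane in NaHCO3-buffered CH2Cl2 returns to 5.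

## Further compounds

F1 | step 5 | 4-[(3-methylbut-2-en-1-yl)oxy]benzoic acid | CC(C)=CCOc1ccc(cc1)C(O)=O
F2 | step 5 | 4-[(3-methylbut-2-en-1-yl)oxy]benzoyl chloride | CC(C)=CCOc1ccc(cc1)C(Cl)=O
F3 | step 5 | 2-methoxy-1-(2,4,6-trihydroxyphenyl)ethan-1-one | COCC(=O)c1c(O)cc(O)cc1O
F4 | step 5 | 2-methoxy-1-{4-[(3-methylbut-2-en-1-yl)oxy]phenyl}-3-(2,4,6-trihydroxyphenyl)propane-1,3-dione (racemic) | COC(C(=O)c1ccc(OCC=C(C)C)cc1)C(=O)c1c(O)cc(O)cc1O
F5 | step 4 | 2,3-dimethoxy-3-{4-[(3-methylbut-2-en-1-yl)oxy]phenyl}prop-2-en-1-ol (E/Z mixture) | COC(CO)=C(OC)c1ccc(OCC=C(C)C)cc1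
F6 | step 4 | 2,3-dimethoxy-3-{4-[(3-methylbut-2-en-1-yl)oxy]phenyl}prop-2-enal (E/Z mixture) | COC(C=O)=C(OC)c1ccc(OCC=C(C)C)cc1
F7 | step 4 | 4-hydroxy-6-(2-hydroxy-3,4-dimethoxy-4-{4-[(3-methylbut-2-en-1-yl)oxy]phenyl}but-3-en-1-yl)-2H-pyran-2-one (racemic, E/Z mixture) | COC(C(O)CC1=CC(O)=CC(=O)O1)=C(OC)c1ccc(OCC=C(C)C)cc1
F8 | step 3 | methyl 2,3,3-trimethoxy-3-{4-[(3-methylbut-2-en-1-yl)oxy]phenyl}propanoate (racemic) | COC(=O)C(OC)C(OC)(OC)c1ccc(OCC=C(C)C)cc1
F9 | step 2 | 4-hydroxybenzaldehyde | O=Cc1ccc(O)cc1
F10 | step 2 | 4-[(3-methylbut-2-en-1-yl)oxy]benzaldehyde | CC(C)=CCOc1ccc(C=O)cc1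
F11 | step 2 | methyl 3-hydroxy-2-methoxy-3-{4-[(3-methylbut-2-en-1-yl)oxy]phenyl}propanoate (mixture of diastereomers) | COC(=O)C(OC)C(O)c1ccc(OCC=C(C)C)cc1
A1 | alternative 1 | 2-methoxy-1-(2,4,6-trihydroxyphenyl)ethan-1-one | COCC(=O)c1c(O)cc(O)cc1O
A2 | alternative 1 | 4-[(3-methylbut-2-en-1-yl)oxy]benzoic anhydride | CC(C)=CCOc1ccc(cc1)C(=O)OC(=O)c1ccc(OCC=C(C)C)cc1
A3 | alternative 2 | 3,5-bis(methoxymethoxy)-2-(trimethylsilyl)phenyl trifluoromethanesulfonate | COCOc1cc(OCOC)c([Si](C)(C)C)c(OS(=O)(=O)C(F)(F)F)c1
A4 | alternative 2 | 3-methoxy-5,7-bis(methoxymethoxy)-2-{4-[(3-methylbut-2-en-1-yl)oxy]phenyl}-4H-chromen-4-one | COCOc1cc(OCOC)c2c(c1)oc(-c1ccc(OCC=C(C)C)cc1)c(OC)c2=O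
A5 | alternative 3 | (E)-1-[2-hydroxy-4,6-bis(methoxymethoxy)phenyl]-3-{4-[(3-methylbut-2-en-1-yl)oxy]phenyl}prop-2-en-1-one | COCOc1cc(O)c(C(=O)/C=C/c2ccc(OCC=C(C)C)cc2)c(OCOC)c1
A6 | alternative 3 | 3-hydroxy-5,7-bis(methoxymethoxy)-2-{4-[(3-methylbut-2-en-1-yl)oxy]phenyl}-4H-chromen-4-one | COCOc1cc(OCOC)c2c(c1)oc(-c1ccc(OCC=C(C)C)cc1)c(O)c2=O
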